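What I want left over in this flask at the end of the run is half of the electrophile, and I ask how much nucleophile leaves it so.

electrophile 20 mM; time 2.5 d

    electrophile + nucleophile → acid set free + target (k1 = 0.00902 M⁻¹ s⁻¹)
    2 electrophile → self-condensation product (k2 = 6.18 × 10⁻⁶ M⁻¹ s⁻¹)
    acid set free → by-product carried off (k3 = 6.82 × 10⁻⁴ s⁻¹)
    nucleophile + acid set free ⇌ protonated nucleophile, settled at all times (K4 = 6320 M⁻¹)

- in percentages every species weighs as the electrophile in it: one self-condensation product counts as two
- where a step has two of a species, its rate is k times that concentration squared, and two are used at each turn
- the amount of nucleophile is what is sought; it is there from the start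
- run time (flask): 2.5 d

- the equivalents of nucleophile at which the part of the electrophile that has reacted at 2.5 d is just 50%

I draw the electrophile used against time. It starts steeply: against the full charge a nucleophile lives about 1.54 h, far shorter than the run of 2.5 d. The acid set free parks nucleophile as protonated nucleophile. By itself the acid has a half-life of 0.282 h, and with 10.0 mM of free nucleophile beside it, about the charge I expect, that stretches to 18.1 h, still shorter than the run. So I draw a knee inside the run, and after it a nearly flat level, with the nucleophile as limiting reagent: electrophile used is nucleophile charged plus what self-condensation takes.

At the end of the run the electrophile is to stand at 10.0 mM. I count the run in the plateau half-life h = 93.6 d, the time self-condensation takes to halve the electrophile from that level; after time t, a fraction 1/(1 + t/h) stands. The run is 0.0267 of h, which takes 0.260 mM. Before the knee the electrophile stands higher than that, up to 20 mM, so I commit to just under 0.487 equiv.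

The forecast says 0.48 equiv, within 0.46 equiv to 0.5 equiv, since “the coupling consumes about one electrophile per nucleophile charged”. Its value lies below mine.

The simulation gives 0.484 equiv. Free nucleophile reads 0% at 2.50 d, and running on from there to 7.50 d with h gives 52.5% used, where the flask reads 52.5%. In the flask at twice the dilution the level is 5.00 mM, so h is 187 d, and adding its share to 0.484 puts the part reacted at 49.0%; that run reads 49.3%.

The numbers of this flask are made up; the flask was simulated.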